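**Remark:** the side chain is read as unbranched pentacosyl (25 carbons, C34H56O4 overall). C2 plus the chain then correspond to the 26 carbons of purchasable hexacosan-1-ol.

## The problem

Target 16 is a 4H-chromen-4-one. Benzene ring A carries oxygen at C5, C7 and C8a (the 1,3,5-pattern of phloroglucinol) and is fused through C4a–C8a to pyranone ring C, which bears an unbranched C25 chain at C2. There is no stereocentre, so the task is connectivity and regiochemistry on ring A.

The bonds to be made are C4–C4a and O1–C8a, on neighbouring ring-A carbons with the C5 oxygen on the other side of C4a, and then O1–C2 of the pyranone. The chain is inert but odd-numbered, so it must come from an even-numbered C26 fatty building block, one carbon of which becomes C2.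

Ring C opens at C2 under hydroxide or alkoxide, so strong aqueous base is excluded once it exists. Free phloroglucinol-type phenols are ambident and oxidise in base, so two oxygens stay masked to the end; the chelated 5-O is easy to free, the 7-O is not. The C26–C36 intermediates are waxes with poor solubility in cold ethers, so chain-bearing steps should be few and run warm where possible.

The feature that makes the key step possible is this: the ring-A bond C4a–C8a carries the acyl carbon C4 and the oxygen O1 on adjacent atoms, and the other neighbour of C4a, C5, bears oxygen. That is the pattern formed when an oxygen nucleophile adds to a 3-alkoxybenzyne at the carbon remote from the alkoxy group and the carbanion beside the alkoxy group captures an acyl group. In addition, C2–C3–C4 stand at the oxidation level of an alk-2-ynoic acid (C4 carboxyl, C2≡C3). So aryne 13 can take up O1 and C4 from one molecule of acid 12 in one operation.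

## Retrosynthesis

**16 ⇒ 15.** The two O–CH3 bonds at C5 and C7 are cut. Methyl is chosen because the methoxy group beside the aryne bond is the regiochemical control element and must survive n-BuLi, fluoride and 125 °C. Benzyl would invite benzylic lithiation in step 2 and silyl would fall to fluoride in step 7. The forward step must cleave both ethers without opening ring C.

**15 ⇒ 14.** O1–C2 is cut. Ynone 14 already holds C2–C3–C4 at the correct oxidation level, so the forward reaction is a redox-neutral 6-endo addition of the phenoxide oxygen to the triple bond. A 1,3-diketone would need a separate acid dehydration.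

**14 ⇒ 13 + 12.** C4–C4a and O(phenol)–C8a are cut together. Cutting only C4–C4a (Friedel–Crafts acylation of a phloroglucinol ether by the ynoyl chloride) needs a Lewis acid that also attacks the ynone, and leaves three equal methoxy groups of which one must be singled out. Cutting only the C–O bond has no sensible forward reaction. The double cut reduces a 36-carbon, tetrasubstituted arene to an eight-carbon aryne 13 and a linear acid 12. The forward reaction must place oxygen at the aryne carbon remote from the flanking methoxy group and acyl at the carbon next to it, and the acyl shift must outrun protonation.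

**13 ⇒ 7 ⇒ 5 ⇒ 2 ⇒ 1.** Aryne 13 comes from silylaryl triflate 7 by fluoride. The C–Si bond of 5 is cut back to carbamate 2 (directed ortho-metalation), and the carbamate comes from phenol 1. The carbamate first directs lithiation to the position between itself and a methoxy group, then is removed to phenol 6 and exchanged for triflate. Phenol 1 is symmetrical, so its two such positions are the same.

**12 ⇒ 11 ⇒ 10 ⇒ 9 ⇒ 8.** C3–C4 is cut (carboxylation of acetylide 11), then C2≡C3 (one-carbon homologation of aldehyde 9 through dibromoalkene 10). C1 of hexacosan-1-ol 8 becomes C2 of the target and its other 25 carbons become the chain, which mirrors the presumed C26 acyl starter of the biosynthesis. This avoids any odd-chain reagent.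

## Roads not taken

**Alternative 1:** The obvious route cuts O1–C2 and C2–C3 (Baker–Venkataraman). Purchased 2-hydroxy-4,6-dimethoxyacetophenone would be esterified with purchased hexacosanoic acid (DCC, DMAP) to 2-acetyl-3,5-dimethoxyphenyl hexacosanoate A1. Base-induced acyl shift would give diketone A2, acid cyclodehydration would give 15, and demethylation would follow as here.
- It is sound and no longer than the chosen route (four linear steps), so the preference is not one of step count.
- Its key step needs the acetyl enolate to attack an enolisable aliphatic ester whose α-CH2 is about as acidic. Ester cleavage through the ketene and intermolecular Claisen condensation therefore compete; the shift is at its best with aroyl esters.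
- The potassium or sodium enolates of A1 and A2 are soaps, which makes the strongly basic step hard to run on a C26 chain.
- All ring-A bonds are bought, so the route gives no regiochemical handle for analogues. The chosen plan is convergent, joins the chain as a carboxylate rather than as an enolate partner, and closes ring C without a dehydration.

**Alternative 2:** A biomimetic fold of a masked pentaketide. Lateral lithiation of 2,6-dimethyl-4H-pyran-4-one and alkylation with 1-bromotetracosane would give 2-methyl-6-pentacosyl-4H-pyran-4-one A3. A second lateral metalation and acylation with a malonyl unit would give keto ester A4. Base (Mg(OMe)2 or KOH) would open the pyranone and a Claisen closure of the future C4a onto the ester carbon would give 16 directly, without protecting groups.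
- Once the pyranone is open, the tetraketo ester can close in at least three six-membered modes (one Claisen, two aldol). Nothing in A4 favours the one that is wanted.
- The second metalation must choose the methyl group over the chain CH2.
- The malonyl acylating agent carries an acidic CH2 that quenches the lateral anion.
- The run-up is three uncertain steps before an uncontrolled key step.

**Alternative 3:** Closure of ring C at C4–C4a. Conjugate addition of phenol 1 to methyl octacos-2-ynoate A5 and saponification would give (Z)-3-(3,5-dimethoxyphenoxy)octacos-2-enoic acid A6. Intramolecular Friedel–Crafts acylation (Eaton's reagent) would give 15.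
- Phenoxide addition to a β-alkyl ynoate is slow and reversible, and gives E/Z mixtures of which only the Z acid A6 can close.
- The electron-rich ring of 1 is also a carbon nucleophile toward the β-carbon, which leads to coumarin A7.
- The enol ether of A6 is labile to the acid needed for closure.
- It needs the same chain-building steps as the chosen route, so nothing is saved.

Key step: step 7

## Route

**Step 1**
Reactants: 1 3,5-dimethoxyphenol
Product: 2 3,5-dimethoxyphenyl N-isopropylcarbamate
Conditions: i-PrNCO, Et3N (cat.), CH2Cl2, rt
Reagents that add atoms: isopropyl isocyanate, CC(C)N=C=O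
Why: Base-catalysed addition of a phenol to an isocyanate; the N-monoalkyl carbamate is a strong ortho-director that can later be removed under mild base.

**Step 2**
Reactants: 2 3,5-dimethoxyphenyl N-isopropylcarbamate
Product: 5 3,5-dimethoxy-2-(trimethylsilyl)phenyl N-isopropylcarbamate, via N-silyl carbamate 3 (not isolated), via N,C-disilyl carbamate 4 (not isolated)
Conditions: TMSOTf, TMEDA, Et2O, 0 °C to rt; n-BuLi, TMEDA, −78 °C; TMSCl, −78 °C to rt; aq. NaHSO4
Reagents that add atoms: chlorotrimethylsilane, C[Si](C)(C)Cl
Why: N-silylation in the flask masks the N–H; directed ortho-metalation then occurs at the position flanked by the carbamate and a methoxy group (two equivalent sites by symmetry), and TMSCl traps the carbanion. The N–Si bond is hydrolysed on work-up.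

**Step 3**
Reactants: 5 3,5-dimethoxy-2-(trimethylsilyl)phenyl N-isopropylcarbamate
Product: 7 3,5-dimethoxy-2-(trimethylsilyl)phenyl trifluoromethanesulfonate, via silylphenol 6 (not isolated)
Conditions: Et2NH, DBU, MeCN, 40 °C; then PhNTf2, rt
Reagents that add atoms: N-phenylbis(trifluoromethanesulfonimide), FC(F)(F)S(=O)(=O)N(c1ccccc1)S(=O)(=O)C(F)(F)F
Why: E1cB cleavage of the N-monoalkyl carbamate gives the phenoxide and isopropyl isocyanate (trapped by Et2NH), and the phenoxide is triflated in the same flask. The medium stays basic, so the electron-rich aryl–silicon bond is not protonated off.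

**Step 4**
Reactants: 8 hexacosan-1-ol
Product: 9 hexacosanal
Conditions: TEMPO (cat.), PhI(OAc)2, CH2Cl2, 35 °C
Reagents that add atoms: none
Why: Oxoammonium-mediated oxidation of a primary alcohol stops at the aldehyde; the warm chlorinated solvent keeps the wax in solution.

**Step 5**
Reactants: 9 hexacosanal
Product: 10 1,1-dibromoheptacos-1-ene
Conditions: CBr4, PPh3, CH2Cl2, 0 °C to rt
Reagents that add atoms: carbon tetrabromide, BrC(Br)(Br)Br
Why: Corey–Fuchs (Ramirez) dibromo-olefination; the new carbon is the future C3.

**Step 6**
Reactants: 10 1,1-dibromoheptacos-1-ene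
Product: 12 octacos-2-ynoic acid, via lithium heptacos-1-yn-1-ide 11 (not isolated)
Conditions: n-BuLi (2.2 equiv), THF, −40 to 0 °C; CO2, −40 °C to rt; 1 M HCl
Reagents that add atoms: carbon dioxide, O=C=O
Why: Second stage of the Corey–Fuchs sequence (Br–Li exchange, Fritsch–Buttenberg–Wiechell shift, deprotonation) gives the acetylide, which is carboxylated; the CO2 carbon is the future C4.

**Step 7**
Reactants: 7 3,5-dimethoxy-2-(trimethylsilyl)phenyl trifluoromethanesulfonate; 12 octacos-2-ynoic acid
Product: 15 5,7-dimethoxy-2-pentacosyl-4H-chromen-4-one, via 3,5-dimethoxybenzyne 13 (not isolated), via hydroxyaryl ynone 14 (not isolated)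
Conditions: 7 (1.5 equiv), CsF (4 equiv), THF, 125 °C (sealed tube); then Et2NH, EtOH, 70 °C
Reagents that add atoms: none
Why: Fluoride removes the silyl group of 7 and triflate leaves, giving aryne 13 with its triple bond between C1 and C2 and methoxy groups on C3 and C5 (aryne numbering; these become C8a, C4a, C5 and C7 of the target). The carboxylate of 12 (RCO2Cs) adds through oxygen to C1, the carbon remote from the C3 methoxy group, because σ-withdrawal by that oxygen distorts the aryne toward attack at C1 and stabilises the carbanion developing at C2; the C5 methoxy group, meta to C1 and para to C2, has only a weak bias that is overridden. The C2 carbanion lies beside the ester carbonyl and attacks it through a four-membered transition state, as in an anionic ortho-Fries shift, and collapse of the adduct breaks the acyl–oxygen bond to give the phenoxide of 14, so the aryne is inserted into the C–O bond of the acid. The closest known reaction type is the addition of carboxylic acids to arynes from silylaryl triflates, which gives ortho-hydroxyaryl ketones, chromanones from acrylic acids and flavones from arylpropiolic acids. Ring C then closes at O1–C2 by 6-endo-dig conjugate addition of the phenoxide oxygen to the ynone, and Et2NH takes any remaining 14 through its enaminone to the same chromone, which excludes 5-exo closure. No stereocentre is formed. Three selectivities are needed: oxygen at C1 and acyl at C2 (secured by the C3 methoxy group); acyl transfer ahead of protonation of the carbanion (secured by the aprotic medium, by excess CsF that binds HF, and by the carbonyl being held next to the carbanion); and attack at the carbonyl carbon rather than the alkyne β-carbon (the short reach of the in-plane carbanion, as the chromanone precedent shows).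

**Step 8**
Reactants: 15 5,7-dimethoxy-2-pentacosyl-4H-chromen-4-one
Product: 16 5,7-dihydroxy-2-pentacosyl-4H-chromen-4-one
Conditions: BBr3 (6 equiv), CH2Cl2, 0 to 40 °C; then MeOH, H2O
Reagents that add atoms: none
Why: Lewis-acid ether cleavage; the C5 ether, chelated to C4=O, should go first and the C7 ether with excess reagent and warming, while the saturated chain and the acid-stable pyranone are untouched.

## Compound list

1 | 3,5-dimethoxyphenol | COc1cc(O)cc(OC)c1 | starting material
2 | 3,5-dimethoxyphenyl N-isopropylcarbamate | CC(C)NC(=O)Oc1cc(OC)cc(OC)c1 | intermediate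
3 | 3,5-dimethoxyphenyl N-isopropyl-N-(trimethylsilyl)carbamate | CC(C)N([Si](C)(C)C)C(=O)Oc1cc(OC)cc(OC)c1 | intermediate
4 | 3,5-dimethoxy-2-(trimethylsilyl)phenyl N-isopropyl-N-(trimethylsilyl)carbamate | CC(C)N([Si](C)(C)C)C(=O)Oc1cc(OC)cc(OC)c1[Si](C)(C)C | intermediate
5 | 3,5-dimethoxy-2-(trimethylsilyl)phenyl N-isopropylcarbamate | CC(C)NC(=O)Oc1cc(OC)cc(OC)c1[Si](C)(C)C | intermediate
6 | 3,5-dimethoxy-2-(trimethylsilyl)phenol | COc1cc(O)c([Si](C)(C)C)c(OC)c1 | intermediate
7 | 3,5-dimethoxy-2-(trimethylsilyl)phenyl trifluoromethanesulfonate | COc1cc(OC)c([Si](C)(C)C)c(OS(=O)(=O)C(F)(F)F)c1 | intermediate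
8 | hexacosan-1-ol | CCCCCCCCCCCCCCCCCCCCCCCCCCO | starting material
9 | hexacosanal | CCCCCCCCCCCCCCCCCCCCCCCCCC=O | intermediate
10 | 1,1-dibromoheptacos-1-ene | CCCCCCCCCCCCCCCCCCCCCCCCCC=C(Br)Br | intermediate
11 | lithium heptacos-1-yn-1-ide | CCCCCCCCCCCCCCCCCCCCCCCCCC#C[Li] | intermediate
12 | octacos-2-ynoic acid | CCCCCCCCCCCCCCCCCCCCCCCCCC#CC(=O)O | intermediate
13 | 3,5-dimethoxybenzyne (1,2-didehydro-3,5-dimethoxybenzene) | COC1=CC(OC)=CC#C1 | intermediate
14 | 1-(2-hydroxy-4,6-dimethoxyphenyl)octacos-2-yn-1-one | CCCCCCCCCCCCCCCCCCCCCCCCCC#CC(=O)c1c(O)cc(OC)cc1OC | intermediate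
15 | 5,7-dimethoxy-2-pentacosyl-4H-chromen-4-one | CCCCCCCCCCCCCCCCCCCCCCCCCc1cc(=O)c2c(OC)cc(OC)cc2o1 | intermediate
16 | 5,7-dihydroxy-2-pentacosyl-4H-chromen-4-one | CCCCCCCCCCCCCCCCCCCCCCCCCc1cc(=O)c2c(O)cc(O)cc2o1 | target

## Count and risks

Total steps: 8. Longest linear sequence: 5 steps (1 → 2 → 5 → 7 → 15 → 16, or 8 → 9 → 10 → 12 → 15 → 16).

**Step 7 (key step).**
- The carbanion at C2 may be protonated before the acyl shift, which stops the sequence at the simple O-aryl ester stage.
- Excess aryne may arylate the phenoxide before ring closure.
- The soap-like cesium carboxylate may dissolve poorly and slow the addition, so that aryne self-reaction takes over.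
- Ring closure may be incomplete or go partly 5-exo before the amine is added.

Fallback (sets out from 10, returns at 15): 10 is converted with n-BuLi into 11 as in step 6, and 11 is added to purchased 2,4,6-trimethoxybenzaldehyde to give racemic 1-(2,4,6-trimethoxyphenyl)octacos-2-yn-1-ol F1. MnO2 in CH2Cl2 oxidises it to 1-(2,4,6-trimethoxyphenyl)octacos-2-yn-1-one F2. BCl3 (CH2Cl2, −78 to 0 °C) removes one ortho methyl group by chelation to the ketone and gives 14, here isolated. Et2NH in EtOH then closes 14 to 15.

**Step 2.**
- Lithiation may occur in part at C4 between the two methoxy groups.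
- The lithiated carbamate may undergo 1,3-acyl shift (anionic Fries) on warming.
- Incomplete N-silylation would let the carbamate fragment under n-BuLi.

Fallback (sets out from 1, returns at 7): amine-mediated ortho-bromination of 1 (NBS, i-Pr2NH cat., CH2Cl2, 0 °C) gives 2-bromo-3,5-dimethoxyphenol F3, purified by chromatography. HMDS gives (2-bromo-3,5-dimethoxyphenoxy)trimethylsilane F4. n-BuLi (THF, −100 to −78 °C) then causes bromine–lithium exchange and 1,3 O→C silyl shift to LiOAr, the lithium phenoxide of 6, and Tf2O added to the same flask gives 7. Here the bromine, not a competition between directing groups, fixes the site of silicon.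

**Step 6.**
- The waxy dibromide may precipitate at low temperature, leaving the exchange and rearrangement incomplete.
- On warming, the acetylide may be butylated by the 1-bromobutane formed.
- Carboxylation of a poorly soluble acetylide may stall.

Fallback (sets out from 9, returns at 12): homologation of 9 with the Ohira–Bestmann reagent (dimethyl 1-diazo-2-oxopropylphosphonate, K2CO3, MeOH/THF, rt to 40 °C) gives heptacos-1-yne F5. Deprotonation with EtMgBr in THF at 50 °C, where the wax is dissolved, followed by CO2 and acid work-up, gives 12.

**Step 8.**
- Cleavage may stop after the chelated C5 ether, since the C7 ether has no neighbouring carbonyl.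
- Forcing the Lewis acid may lead to bromide attack on ring C.
- The product may be lost through poor solubility of the boron complexes.

Fallback (sets out from 15, returns at 16): BCl3 (CH2Cl2, 0 °C) cleaves only the chelated ether and gives 5-hydroxy-7-methoxy-2-pentacosyl-4H-chromen-4-one F6. A melt of pyridine hydrochloride at 190 °C then cleaves the C7 ether by chloride attack on the protonated ether, and gives 16.

## Further compounds

F1 | step 7 | 1-(2,4,6-trimethoxyphenyl)octacos-2-yn-1-ol (racemic) | CCCCCCCCCCCCCCCCCCCCCCCCCC#CC(O)c1c(OC)cc(OC)cc1OC
F2 | step 7 | 1-(2,4,6-trimethoxyphenyl)octacos-2-yn-1-one | CCCCCCCCCCCCCCCCCCCCCCCCCC#CC(=O)c1c(OC)cc(OC)cc1OC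
F3 | step 2 | 2-bromo-3,5-dimethoxyphenol | COc1cc(O)c(Br)c(OC)c1
F4 | step 2 | (2-bromo-3,5-dimethoxyphenoxy)trimethylsilane | COc1cc(O[Si](C)(C)C)c(Br)c(OC)c1
F5 | step 6 | heptacos-1-yne | CCCCCCCCCCCCCCCCCCCCCCCCCC#C
F6 | step 8 | 5-hydroxy-7-methoxy-2-pentacosyl-4H-chromen-4-one | CCCCCCCCCCCCCCCCCCCCCCCCCc1cc(=O)c2c(O)cc(OC)cc2o1
A1 | alternative 1 | 2-acetyl-3,5-dimethoxyphenyl hexacosanoate | CCCCCCCCCCCCCCCCCCCCCCCCCC(=O)Oc1cc(OC)cc(OC)c1C(C)=O
A2 | alternative 1 | 1-(2-hydroxy-4,6-dimethoxyphenyl)octacosane-1,3-dione | CCCCCCCCCCCCCCCCCCCCCCCCCC(=O)CC(=O)c1c(O)cc(OC)cc1OC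
A3 | alternative 2 | 2-methyl-6-pentacosyl-4H-pyran-4-one | CCCCCCCCCCCCCCCCCCCCCCCCCc1cc(=O)cc(C)o1
A4 | alternative 2 | methyl 3-oxo-4-(4-oxo-6-pentacosyl-4H-pyran-2-yl)butanoate | CCCCCCCCCCCCCCCCCCCCCCCCCc1cc(=O)cc(CC(=O)CC(=O)OC)o1
A5 | alternative 3 | methyl octacos-2-ynoate | CCCCCCCCCCCCCCCCCCCCCCCCCC#CC(=O)OC
A6 | alternative 3 | (Z)-3-(3,5-dimethoxyphenoxy)octacos-2-enoic acid | CCCCCCCCCCCCCCCCCCCCCCCCC/C(Oc1cc(OC)cc(OC)c1)=C/C(=O)O
A7 | alternative 3 | 5,7-dimethoxy-4-pentacosyl-2H-chromen-2-one | CCCCCCCCCCCCCCCCCCCCCCCCCc1cc(=O)oc2cc(OC)cc(OC)c12
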